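**Retrosynthetic overview**
1. Target 12 ← tri-MOM flavanone 11 by global acetal cleavage (last step).
2. 11 ← chromone 5 + arylboronic acid 10. The C2–C1' bond and the only stereocentre are made together by a Rh-catalysed enantioselective 1,4-arylation of an intact chromone, with no chalcone or oxa-Michael closure.
3. 5 ← 6,8-diiodochromone 3 by a one-pot double Stille prenylation; 3 ← commercial 7-hydroxychromone 1 by diiodination and MOM protection.
4. 10 ← 4-bromoresorcinol 6 by MOM protection and Br/Li exchange–borylation.
5. Ring order: no ring is formed. The benzopyranone (A/C) is bought intact and only its C2=C3 bond is saturated by the arylation; the B ring is attached last as the nucleophile.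

Assumption: the stereodescriptor in the target SMILES corresponds to (2S) (O1 > C1' > C3 > H), and 1, 4, 6 and both enantiomers of MeO-F12-BIPHEP are taken as commercially available.

Step 1
Reactants: 1 7-hydroxy-4H-chromen-4-one
Product: 2 7-hydroxy-6,8-diiodo-4H-chromen-4-one
Conditions: NIS (2.1 equiv), p-TsOH·H2O (10 mol %), MeCN, 0 °C → rt
Reagents that add atoms: N-iodosuccinimide, O=C1CCC(=O)N1I
Why: Electrophilic aromatic iodination (SEAr): the 7-OH activates only its two ortho positions C6 and C8, whereas C5 is meta and the push–pull pyranone C3 is far less nucleophilic, so two equivalents of I+ give the 6,8-diiodide.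

Step 2
Reactants: 2 7-hydroxy-6,8-diiodo-4H-chromen-4-one
Product: 3 6,8-diiodo-7-(methoxymethoxy)-4H-chromen-4-one
Conditions: MOMCl (1.5 equiv), K2CO3 (2.5 equiv), DMF, 0 °C → rt
Reagents that add atoms: chloromethyl methyl ether, COCCl
Why: Williamson-type O-alkylation (MOM protection): the strongly acidic vinylogous-acid phenol is fully ionised by K2CO3, and the small SN1-like electrophile MOMCl reaches the oxygen despite the two flanking iodines.

Step 3
Reactants: 3 6,8-diiodo-7-(methoxymethoxy)-4H-chromen-4-one; 4 tributyl(3-methylbut-2-en-1-yl)stannane (3 equiv)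
Product: 5 7-(methoxymethoxy)-6,8-bis(3-methylbut-2-en-1-yl)-4H-chromen-4-one
Conditions: Pd(PPh3)4 (10 mol %), DMF, 90 °C; chromatography on 10% K2CO3–silica
Reagents that add atoms: none
Why: Double Migita–Kosugi–Stille coupling: Pd(0) inserts into both aryl C–I bonds, the prenyl group is transferred from tin, and reductive elimination from the less hindered CH2 terminus of the η3-prenyl-Pd gives the linear prenyl arene; the chromone enone and MOM acetal are inert to neutral Pd(0)/stannane.

Step 4
Reactants: 6 4-bromobenzene-1,3-diol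
Product: 7 1-bromo-2,4-bis(methoxymethoxy)benzene
Conditions: MOMCl (2.6 equiv), K2CO3 (4 equiv), acetone, 0 °C → rt
Reagents that add atoms: chloromethyl methyl ether, COCCl
Why: Williamson-type double O-alkylation (MOM protection) of both phenols; the aryl bromide is untouched.

Step 5
Reactants: 7 1-bromo-2,4-bis(methoxymethoxy)benzene
Product: 10 [2,4-bis(methoxymethoxy)phenyl]boronic acid, via aryllithium 8 (not isolated), via lithium aryl(triisopropoxy)borate 9 (not isolated)
Conditions: n-BuLi (1.05 equiv), THF, −78 °C, 20 min; B(Oi-Pr)3 (1.5 equiv), −78 °C → 0 °C; 1 M aq HCl to pH 5–6, 0 °C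
Reagents that add atoms: triisopropyl borate, CC(C)OB(OC(C)C)OC(C)C; water, O; n-butyllithium, [Li]CCCC (lithium only in intermediates 8 and 9)
Why: Bromine–lithium exchange followed by electrophilic borylation: exchange at −78 °C is faster than ortho-lithiation between the two OMOM groups, the ortho-OMOM-chelated aryllithium is trapped by the borate as the ate complex, and hydrolysis at pH 5–6 frees the boronic acid without cleaving the MOM acetals or causing protodeboronation.

Step 6
Reactants: 5 7-(methoxymethoxy)-6,8-bis(3-methylbut-2-en-1-yl)-4H-chromen-4-one; 10 [2,4-bis(methoxymethoxy)phenyl]boronic acid (3 equiv, added in portions)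
Product: 11 (2S)-2-[2,4-bis(methoxymethoxy)phenyl]-7-(methoxymethoxy)-6,8-bis(3-methylbut-2-en-1-yl)-2,3-dihydro-4H-chromen-4-one
Conditions: [Rh(OH)((S)-MeO-F12-BIPHEP)]2 (3 mol % Rh, preformed from [Rh(OH)(cod)]2 and ligand), CH2Cl2/H2O 10:1, 30 °C
Reagents that add atoms: none
Why: Hayashi–Miyaura-type Rh(I)-catalysed asymmetric 1,4-addition to a chromone: the aryl–Rh(I) formed by transmetalation from 10 inserts the C2=C3 bond on the enantioface left open by the C2-symmetric electron-poor bisphosphine, and water protonates the oxa-π-allyl rhodium at C3; the (S)-ligand is chosen by the quadrant model that gives (S)-3-arylcyclohexanones, which maps onto (2S) here (this sense is a model-based prediction to be confirmed on the first run by chiral HPLC and CD, where (2S)-flavanones show a positive band near 330 nm and a negative band near 290 nm, with the antipodal ligand equally available), CH2Cl2 tempers the catalyst so the product ketone is not arylated again, and the unactivated trisubstituted prenyl alkenes and MOM acetals are inert to the neutral Rh–OH catalyst.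

Step 7
Reactants: 11 (2S)-2-[2,4-bis(methoxymethoxy)phenyl]-7-(methoxymethoxy)-6,8-bis(3-methylbut-2-en-1-yl)-2,3-dihydro-4H-chromen-4-one
Product: 12 (2S)-2-(2,4-dihydroxyphenyl)-7-hydroxy-6,8-bis(3-methylbut-2-en-1-yl)-2,3-dihydro-4H-chromen-4-one
Conditions: 1.25 M HCl in anhydrous MeOH, 0 °C → 25 °C, monitored by HPLC; NaHCO3 quench to pH 6–7
Reagents that add atoms: none
Why: Acid-catalysed transacetalisation of the three aryl MOM ethers, with methanol trapping the methoxymethyl cation so it cannot C-alkylate the freed resorcinol ring; at room temperature without base the prenyl groups do not cyclise onto the 7-OH, and C2 is not epimerised because neither the enolate/quinone-methide ring opening nor benzylic ionisation is accessible.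

**Compound list**
1 | 7-hydroxy-4H-chromen-4-one | O=c1ccoc2cc(O)ccc12 | starting material
2 | 7-hydroxy-6,8-diiodo-4H-chromen-4-one | O=c1ccoc2c(I)c(O)c(I)cc12 | intermediate
3 | 6,8-diiodo-7-(methoxymethoxy)-4H-chromen-4-one | O=c1ccoc2c(I)c(OCOC)c(I)cc12 | intermediate
4 | tributyl(3-methylbut-2-en-1-yl)stannane | CCCC[Sn](CCCC)(CCCC)CC=C(C)C | starting material
5 | 7-(methoxymethoxy)-6,8-bis(3-methylbut-2-en-1-yl)-4H-chromen-4-one | O=c1ccoc2c(CC=C(C)C)c(OCOC)c(CC=C(C)C)cc12 | intermediate
6 | 4-bromobenzene-1,3-diol | Oc1ccc(Br)c(O)c1 | starting material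
7 | 1-bromo-2,4-bis(methoxymethoxy)benzene | COCOc1ccc(Br)c(OCOC)c1 | intermediate
8 | [2,4-bis(methoxymethoxy)phenyl]lithium | [Li]c1ccc(OCOC)cc1OCOC | intermediate (not isolated)
9 | lithium [2,4-bis(methoxymethoxy)phenyl]tri(propan-2-yloxy)borate | [Li+].CC(C)O[B-](OC(C)C)(OC(C)C)c1ccc(OCOC)cc1OCOC | intermediate (not isolated)
10 | [2,4-bis(methoxymethoxy)phenyl]boronic acid | COCOc1ccc(B(O)O)c(OCOC)c1 | intermediate
11 | (2S)-2-[2,4-bis(methoxymethoxy)phenyl]-7-(methoxymethoxy)-6,8-bis(3-methylbut-2-en-1-yl)-2,3-dihydro-4H-chromen-4-one | CC(C)=CCc1cc2c(c(CC=C(C)C)c1OCOC)O[C@H](c1ccc(OCOC)cc1OCOC)CC2=O | intermediate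
12 | (2S)-2-(2,4-dihydroxyphenyl)-7-hydroxy-6,8-bis(3-methylbut-2-en-1-yl)-2,3-dihydro-4H-chromen-4-one | CC(C)=CCc1cc2c(c(CC=C(C)C)c1O)O[C@H](c1ccc(O)cc1O)CC2=O | target

**Totals**
Total step count: 7. Longest linear sequence: 5 steps (1 → 2 → 3 → 5 → 11 → 12); the two-step synthesis of 10 is a convergent branch.

**Three steps most likely to fail, with fallbacks**

Step 6 (asymmetric 1,4-arylation). The chromone is electron-rich, the boronic acid is ortho-substituted and prone to protodeboronation, and the facial sense rests on a model. Fallback: set out from 5 and 10 and give up catalyst control. The far more active achiral [Rh(OH)(cod)]2 (3 mol %, dioxane/H2O, 40 °C) gives racemic 2-[2,4-bis(methoxymethoxy)phenyl]-7-(methoxymethoxy)-6,8-bis(3-methylbut-2-en-1-yl)-2,3-dihydro-4H-chromen-4-one F1. This is resolved by a Noyori asymmetric-transfer-hydrogenation kinetic resolution (RuCl[(R,R)-TsDPEN](p-cymene), HCO2H/Et3N 5:2, EtOAc, rt, stopped at about 52–55% conversion). The catalyst, which makes (R)-benzylic carbinols, should reduce the (2R)-ketone to the cis alcohol (2R,4R)-2-[2,4-bis(methoxymethoxy)phenyl]-7-(methoxymethoxy)-6,8-bis(3-methylbut-2-en-1-yl)-3,4-dihydro-2H-chromen-4-ol F2 and leave the (2S)-ketone; which enantiomer is consumed is checked by chiral HPLC on the racemate. The ketone is separated from F2 on silica, and the route is rejoined at 11. Prenyl alkenes and MOM ethers are inert to these conditions.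

Step 3 (double prenyl Stille). The risks are γ-attack giving reverse-prenyl isomers, β-hydride loss from prenyl-Pd giving proto-deiodination, and incomplete second coupling. Fallback: set out from 3 and install the carbons in two stages. A double Stille coupling with allyltributylstannane (Pd(PPh3)4, DMF, 90 °C; no regiochemical ambiguity) gives 6,8-diallyl-7-(methoxymethoxy)-4H-chromen-4-one F3. Double olefin cross-metathesis with excess 2-methylbut-2-ene (Grubbs II, CH2Cl2, 40 °C) then converts both allyl groups into prenyl groups, rejoining the route at 5. The electron-poor chromone C2=C3 bond does not take part in metathesis.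

Step 7 (global MOM removal). The risks are acid-induced cyclisation of a prenyl group onto the 7-OH, HCl or MeOH addition to the alkenes, and erosion of ee. Fallback: set out from 11 and avoid protic acid by exchanging the protecting groups. TESOTf/2,2'-bipyridyl (MeCN/CH2Cl2, 0 °C → rt, buffered aqueous work-up) converts the three aryl MOM ethers directly into aryl silyl ethers, giving (2S)-2-[2,4-bis(triethylsilyloxy)phenyl]-6,8-bis(3-methylbut-2-en-1-yl)-7-(triethylsilyloxy)-2,3-dihydro-4H-chromen-4-one F4. Non-basic fluoride (Et3N·3HF, THF, 0 °C) then removes the silyl groups without generating a free phenoxide, rejoining the route at 12.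

**Further compounds**
F1 | step 6 | racemic 2-[2,4-bis(methoxymethoxy)phenyl]-7-(methoxymethoxy)-6,8-bis(3-methylbut-2-en-1-yl)-2,3-dihydro-4H-chromen-4-one | CC(C)=CCc1cc2c(c(CC=C(C)C)c1OCOC)OC(c1ccc(OCOC)cc1OCOC)CC2=O
F2 | step 6 | (2R,4R)-2-[2,4-bis(methoxymethoxy)phenyl]-7-(methoxymethoxy)-6,8-bis(3-methylbut-2-en-1-yl)-3,4-dihydro-2H-chromen-4-ol | CC(C)=CCc1cc2c(c(CC=C(C)C)c1OCOC)O[C@@H](c1ccc(OCOC)cc1OCOC)C[C@H]2O
F3 | step 3 | 6,8-diallyl-7-(methoxymethoxy)-4H-chromen-4-one | O=c1ccoc2c(CC=C)c(OCOC)c(CC=C)cc12
F4 | step 7 | (2S)-2-[2,4-bis(triethylsilyloxy)phenyl]-6,8-bis(3-methylbut-2-en-1-yl)-7-(triethylsilyloxy)-2,3-dihydro-4H-chromen-4-one | CC(C)=CCc1cc2c(c(CC=C(C)C)c1O[Si](CC)(CC)CC)O[C@H](c1ccc(O[Si](CC)(CC)CC)cc1O[Si](CC)(CC)CC)CC2=O
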